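The retrosynthesis first returns both hydroxymethyl groups to formyl groups and removes the bromines at C5 (ring A) and C4' (ring B), each of which sits ortho to a phenol and can be introduced last.
It then cuts two carbon–oxygen bonds of ring B in one operation, the diaryl ether bond C1'–O and the phenolic bond C6'–O, leading back to a C1'–C6' aryne, a ring-A aryloxide and an electrophilic oxygen source.
The enabling feature is the vicinal pair C1' (O-aryl) and C6' (OH) on ring B with the C5' oxygen directly beside it: a methoxy group on C5' polarises the aryne so that the aryloxide enters at C1' and the metal ends on C6'.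
Forward, ring B is prepared from isovanillin (iodination, sulfonylation, acetalization) and ring A from 2-bromoisovanillin (acetalization); the halves are joined in the aryne step, then the acetals and methyl ethers are removed, both rings are brominated and both aldehydes are reduced.
No ring is formed, since both benzene rings are bought, and the target has no stereocenter, so only regiochemistry has to be controlled.

Key step: step 5

Remark: ring A is numbered C1 (CH2OH), C2 (Br), C3 (O-aryl), C4 (OH), C5 (Br) and ring B C1' (O-aryl), C2' (CH2OH), C3' (H), C4' (Br), C5' (OH), C6' (OH); isovanillin, 2-bromoisovanillin and 4-chlorobenzenesulfonyl chloride are taken as commercial.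

Step 1
Reactants: 1 3-hydroxy-4-methoxybenzaldehyde (isovanillin)
Product: 2 3-hydroxy-2-iodo-4-methoxybenzaldehyde (2-iodoisovanillin)
Conditions: ICl, pyridine, 1,4-dioxane, 0 °C → rt
Reagents that add atoms: iodine monochloride, ClI
Why: Electrophilic aromatic iodination in which the free hydroxyl directs the iodine to its ortho position between the hydroxyl and formyl groups, the established outcome for isovanillin under these conditions.

Step 2
Reactants: 2 3-hydroxy-2-iodo-4-methoxybenzaldehyde; 3 4-chlorobenzenesulfonyl chloride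
Product: 4 3-formyl-2-iodo-6-methoxyphenyl 4-chlorobenzenesulfonate
Conditions: Et3N, DMAP (cat.), CH2Cl2, 0 °C → rt
Reagents that add atoms: none
Why: O-Sulfonylation of a phenol under nucleophilic catalysis, installing a leaving group that tolerates iodine–magnesium exchange at −78 °C yet departs on warming.

Step 3
Reactants: 4 3-formyl-2-iodo-6-methoxyphenyl 4-chlorobenzenesulfonate
Product: 5 3-(dimethoxymethyl)-2-iodo-6-methoxyphenyl 4-chlorobenzenesulfonate
Conditions: HC(OMe)3, MeOH, TsOH·H2O (cat.), 50 °C; then Et3N
Reagents that add atoms: trimethyl orthoformate, COC(OC)OC; methanol, CO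
Why: Acid-catalysed acetalization driven by the orthoformate as water scavenger, which leaves the aryl iodide and aryl sulfonate untouched and masks the formyl group against the organomagnesium reagents and the peroxide of step 5.

Step 4
Reactants: 6 2-bromo-3-hydroxy-4-methoxybenzaldehyde (2-bromoisovanillin)
Product: 7 2-bromo-3-(dimethoxymethyl)-6-methoxyphenol
Conditions: HC(OMe)3, MeOH, TsOH·H2O (cat.), rt; then Et3N
Reagents that add atoms: trimethyl orthoformate, COC(OC)OC; methanol, CO
Why: Acid-catalysed acetalization with trimethyl orthoformate, in which the phenol stays free and the acetal is preserved by neutralising the acid before concentration.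

Step 5
Reactants: 5 3-(dimethoxymethyl)-2-iodo-6-methoxyphenyl 4-chlorobenzenesulfonate; 7 2-bromo-3-(dimethoxymethyl)-6-methoxyphenol
Product: 13 2-[2-bromo-3-(dimethoxymethyl)-6-methoxyphenoxy]-3-(dimethoxymethyl)-6-methoxyphenol, via chloromagnesium aryloxide of ring A 8 (not isolated), via ortho-sulfonyloxy aryl Grignard reagent 9 (not isolated), via ring-B aryne 10 (not isolated), via C6' arylmagnesium adduct 11 (not isolated), via dimethyl arylboronate 12 (not isolated)
Conditions: 7 (2.0 equiv), iPrMgCl (2.0 equiv), THF, −20 °C; separately 5, iPrMgCl (1.05 equiv), THF, −78 °C; combine, −78 °C → rt; B(OMe)3, −20 °C → rt; 30% H2O2, aq. NaOH, 0 °C; work-up at pH 7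
Reagents that add atoms: hydrogen peroxide, OO
Why: Proposed new method: iodine–magnesium exchange on 5 at −78 °C gives Grignard reagent 9, which on warming expels 4-chlorobenzenesulfonate to form aryne 10; the chloromagnesium aryloxide 8 adds through oxygen to C1' and leaves magnesium on C6' (11), trimethyl borate converts this into boronate 12, and alkaline hydrogen peroxide then delivers the phenol by aryl migration from boron to oxygen. The closest known reactions are the additions of magnesium thiolates and magnesium amides to arynes generated from 2-iodoaryl sulfonates, followed by electrophilic trapping of the new aryl Grignard reagent, and the O–H insertion of phenols into arynes; an aryloxide in this three-component role has no precedent. No ring is closed and no stereocenter is formed. The selectivity required is attack at C1' and not at C6': the C5' methoxy group distorts the triple bond so that C1' is the more electrophilic carbon and the developing carbanion on C6' lies beside the inductively withdrawing oxygen, where O–Mg coordination also holds it, while the acetal carbon on C2' opposes this only weakly and may guide the magnesium aryloxide to C1' by chelation. The aryloxide is used in excess and without any proton source so that it outcompetes addition of 9 to the aryne and so that 11 survives until borylation; the ring-A bromide is inert to isopropylmagnesium chloride at these temperatures, and the acetals shield both formyl carbons from the Grignard reagents and from Dakin oxidation.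

Step 6
Reactants: 13 2-[2-bromo-3-(dimethoxymethyl)-6-methoxyphenoxy]-3-(dimethoxymethyl)-6-methoxyphenol
Product: 14 2-(2-bromo-3-formyl-6-methoxyphenoxy)-3-hydroxy-4-methoxybenzaldehyde
Conditions: 1 M HCl, THF, rt
Reagents that add atoms: water, O
Why: Acid-catalysed acetal hydrolysis, to which the aryl methyl ethers, the diaryl ether and the aryl bromide are inert.

Step 7
Reactants: 14 2-(2-bromo-3-formyl-6-methoxyphenoxy)-3-hydroxy-4-methoxybenzaldehyde
Product: 15 2-(2-bromo-3-formyl-6-hydroxyphenoxy)-3,4-dihydroxybenzaldehyde
Conditions: BBr3 (excess), CH2Cl2, −78 °C → rt; then H2O, 0 °C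
Reagents that add atoms: none
Why: Lewis-acid cleavage of aryl methyl ethers with boron tribromide, in which bromide attacks the methyl carbon of the boron-complexed ethers while the diaryl ether offers no alkyl carbon and the aldehydes are recovered on aqueous work-up.

Step 8
Reactants: 15 2-(2-bromo-3-formyl-6-hydroxyphenoxy)-3,4-dihydroxybenzaldehyde
Product: 16 5-bromo-2-(2,5-dibromo-3-formyl-6-hydroxyphenoxy)-3,4-dihydroxybenzaldehyde
Conditions: Br2 (2.05 equiv), NaOAc, AcOH, rt
Reagents that add atoms: bromine, BrBr
Why: Electrophilic aromatic bromination, one bromine per ring: on ring A, C5 is the only position ortho to the free C4 hydroxyl, and on ring B, C4' is ortho to the C5' hydroxyl, para to the ether oxygen on C1' and meta to the formyl group, whereas the rival C3' has only one para hydroxyl and lies ortho to the formyl group.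

Step 9
Reactants: 16 5-bromo-2-(2,5-dibromo-3-formyl-6-hydroxyphenoxy)-3,4-dihydroxybenzaldehyde
Product: 17 6-bromo-3-[2,5-dibromo-6-hydroxy-3-(hydroxymethyl)phenoxy]-4-(hydroxymethyl)benzene-1,2-diol (target)
Conditions: NaBH4, THF/MeOH, 0 °C; then aq. NH4Cl (pH 6)
Reagents that add atoms: none
Why: Hydride reduction of two aryl aldehydes with NaBH4, which spares aryl bromides, phenols and the diaryl ether, with a near-neutral work-up to avoid ionisation of the para-hydroxybenzyl alcohols.

Compound list
1 | 3-hydroxy-4-methoxybenzaldehyde (isovanillin) | COc1ccc(C=O)cc1O | starting material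
2 | 3-hydroxy-2-iodo-4-methoxybenzaldehyde | COc1ccc(C=O)c(I)c1O | intermediate
3 | 4-chlorobenzenesulfonyl chloride | O=S(=O)(Cl)c1ccc(Cl)cc1 | starting material
4 | 3-formyl-2-iodo-6-methoxyphenyl 4-chlorobenzenesulfonate | COc1ccc(C=O)c(I)c1OS(=O)(=O)c1ccc(Cl)cc1 | intermediate
5 | 3-(dimethoxymethyl)-2-iodo-6-methoxyphenyl 4-chlorobenzenesulfonate | COC(OC)c1ccc(OC)c(OS(=O)(=O)c2ccc(Cl)cc2)c1I | intermediate
6 | 2-bromo-3-hydroxy-4-methoxybenzaldehyde (2-bromoisovanillin) | COc1ccc(C=O)c(Br)c1O | starting material
7 | 2-bromo-3-(dimethoxymethyl)-6-methoxyphenol | COC(OC)c1ccc(OC)c(O)c1Br | intermediate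
8 | chloromagnesium 2-bromo-3-(dimethoxymethyl)-6-methoxyphenolate | COC(OC)c1ccc(OC)c(O[Mg]Cl)c1Br | intermediate
9 | [2-(4-chlorobenzenesulfonyloxy)-6-(dimethoxymethyl)-3-methoxyphenyl]magnesium chloride | COC(OC)c1ccc(OC)c(OS(=O)(=O)c2ccc(Cl)cc2)c1[Mg]Cl | intermediate
10 | 3-(dimethoxymethyl)-6-methoxy-1,2-didehydrobenzene | COC(OC)C1=CC=C(OC)C#C1 | intermediate
11 | [2-[2-bromo-3-(dimethoxymethyl)-6-methoxyphenoxy]-3-(dimethoxymethyl)-6-methoxyphenyl]magnesium chloride | COC(OC)c1ccc(OC)c([Mg]Cl)c1Oc1c(Br)c(C(OC)OC)ccc1OC | intermediate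
12 | dimethyl [2-[2-bromo-3-(dimethoxymethyl)-6-methoxyphenoxy]-3-(dimethoxymethyl)-6-methoxyphenyl]boronate | COC(OC)c1ccc(OC)c(B(OC)OC)c1Oc1c(Br)c(C(OC)OC)ccc1OC | intermediate
13 | 2-[2-bromo-3-(dimethoxymethyl)-6-methoxyphenoxy]-3-(dimethoxymethyl)-6-methoxyphenol | COC(OC)c1ccc(OC)c(O)c1Oc1c(Br)c(C(OC)OC)ccc1OC | intermediate
14 | 2-(2-bromo-3-formyl-6-methoxyphenoxy)-3-hydroxy-4-methoxybenzaldehyde | COc1ccc(C=O)c(Oc2c(Br)c(C=O)ccc2OC)c1O | intermediate
15 | 2-(2-bromo-3-formyl-6-hydroxyphenoxy)-3,4-dihydroxybenzaldehyde | O=Cc1ccc(O)c(O)c1Oc1c(Br)c(C=O)ccc1O | intermediate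
16 | 5-bromo-2-(2,5-dibromo-3-formyl-6-hydroxyphenoxy)-3,4-dihydroxybenzaldehyde | O=Cc1cc(Br)c(O)c(O)c1Oc1c(Br)c(C=O)cc(Br)c1O | intermediate
17 | 6-bromo-3-[2,5-dibromo-6-hydroxy-3-(hydroxymethyl)phenoxy]-4-(hydroxymethyl)benzene-1,2-diol | OCc1cc(Br)c(O)c(Oc2c(CO)cc(Br)c(O)c2O)c1Br | target

Total step count: 9. Longest linear sequence: 8 steps (steps 1, 2, 3, 5, 6, 7, 8, 9).

Steps most likely to fail

Step 5. The hindered magnesium aryloxide may add through oxygen too slowly, so that the aryne is consumed by the Grignard reagent formed from 5 or by self-reaction. The aryloxide may also attack through its free para carbon, attack at C6' may erode the regiochemistry, or the C6' arylmagnesium may be protonated before borylation. The fallback uses known chemistry, sets out from 6 and returns at 15. 2-Bromoisovanillin 6 is heated with K2CO3 in DMAc at 120 °C with commercial 2-fluoro-3,4-dimethoxybenzaldehyde (COc1ccc(C=O)c(F)c1OC). This is a nucleophilic aromatic substitution in which the ortho formyl group activates the fluoride, and it should give 2-(2-bromo-3-formyl-6-methoxyphenoxy)-3,4-dimethoxybenzaldehyde F1. BBr3 in CH2Cl2 then cleaves its three methyl ethers to give 15. In this variant the C6' oxygen is bought with ring B instead of being installed.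

Step 8. On ring B, bromination para to the C6' hydroxyl (at C3') may compete with attack at C4'; a third bromine may enter, or bromine may oxidise the free catechol. The fallback sets out from 13 and returns at 16; it masks the C6' oxygen as an ester so that the C5' hydroxyl is the only strong donor on ring B and no free catechol meets bromine. Compound 13 is acylated with pivaloyl chloride (Et3N, DMAP, CH2Cl2) to give 2-[2-bromo-3-(dimethoxymethyl)-6-methoxyphenoxy]-3-(dimethoxymethyl)-6-methoxyphenyl 2,2-dimethylpropanoate F2. Hydrolysis of the acetals (1 M HCl, THF) gives 2-(2-bromo-3-formyl-6-methoxyphenoxy)-3-formyl-6-methoxyphenyl 2,2-dimethylpropanoate F3. BBr3 in CH2Cl2 at −78 → 0 °C cleaves the two methyl ethers to give 2-(2-bromo-3-formyl-6-hydroxyphenoxy)-3-formyl-6-hydroxyphenyl 2,2-dimethylpropanoate F4. Bromination (Br2, NaOAc, AcOH) should then give 5-bromo-2-(2,5-dibromo-3-formyl-6-hydroxyphenoxy)-3-formyl-6-hydroxyphenyl 2,2-dimethylpropanoate F5, and methanolysis of the ester (K2CO3, MeOH, rt) returns 16.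

Step 9. In the basic borohydride medium the aldehydes are deactivated as phenoxides. The para-hydroxybenzyl alkoxides formed may lose hydroxide to quinone methides, which are reduced further or captured by methanol; the same ionisation can occur during work-up. The fallback sets out from 16 and returns at 17; it reduces the aldehydes while the phenols are protected. Acetylation (Ac2O, pyridine, DMAP) gives 3-(6-acetoxy-2,5-dibromo-3-formylphenoxy)-6-bromo-4-formyl-1,2-phenylene diacetate F6. Borane–tetrahydrofuran at 0 °C reduces both aldehydes to give 3-[6-acetoxy-2,5-dibromo-3-(hydroxymethyl)phenoxy]-6-bromo-4-(hydroxymethyl)-1,2-phenylene diacetate F7. Hydrazine hydrate in THF/MeOH at 0 °C then removes the three aryl acetates under mild conditions to give 17.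

Further compounds
F1 | step 5 | 2-(2-bromo-3-formyl-6-methoxyphenoxy)-3,4-dimethoxybenzaldehyde | COc1ccc(C=O)c(Oc2c(Br)c(C=O)ccc2OC)c1OC
F2 | step 8 | 2-[2-bromo-3-(dimethoxymethyl)-6-methoxyphenoxy]-3-(dimethoxymethyl)-6-methoxyphenyl 2,2-dimethylpropanoate | COC(OC)c1ccc(OC)c(OC(=O)C(C)(C)C)c1Oc1c(Br)c(C(OC)OC)ccc1OC
F3 | step 8 | 2-(2-bromo-3-formyl-6-methoxyphenoxy)-3-formyl-6-methoxyphenyl 2,2-dimethylpropanoate | COc1ccc(C=O)c(Oc2c(Br)c(C=O)ccc2OC)c1OC(=O)C(C)(C)C
F4 | step 8 | 2-(2-bromo-3-formyl-6-hydroxyphenoxy)-3-formyl-6-hydroxyphenyl 2,2-dimethylpropanoate | O=Cc1ccc(O)c(OC(=O)C(C)(C)C)c1Oc1c(Br)c(C=O)ccc1O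
F5 | step 8 | 5-bromo-2-(2,5-dibromo-3-formyl-6-hydroxyphenoxy)-3-formyl-6-hydroxyphenyl 2,2-dimethylpropanoate | O=Cc1cc(Br)c(O)c(OC(=O)C(C)(C)C)c1Oc1c(Br)c(C=O)cc(Br)c1O
F6 | step 9 | 3-(6-acetoxy-2,5-dibromo-3-formylphenoxy)-6-bromo-4-formyl-1,2-phenylene diacetate | CC(=O)Oc1c(Br)cc(C=O)c(Oc2c(Br)c(C=O)cc(Br)c2OC(C)=O)c1OC(C)=O
F7 | step 9 | 3-[6-acetoxy-2,5-dibromo-3-(hydroxymethyl)phenoxy]-6-bromo-4-(hydroxymethyl)-1,2-phenylene diacetate | CC(=O)Oc1c(Br)cc(CO)c(Oc2c(Br)c(CO)cc(Br)c2OC(C)=O)c1OC(C)=O
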